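**Remarks on the chemistry**

- The SMILES has no stereocentre and no stereogenic double bond. The target (6-hydroxykaempferol 3-O-sulfate) is achiral, so "single enantiomer" reduces to the correct constitution.
- Sulfate half-esters are written as hydrogen sulfates, as in the target SMILES. In the flask they are potassium salts (counter-ions are not tracked in the SMILES), and the free acid of 11 is released only at the very end by cold H+ exchange.

## The problem

The target is a flavone: benzene ring A fused to 4-pyranone ring C (O1, C2–C4, C4a, C8a), with a 4-hydroxyphenyl ring B on C2. The carbon skeleton is easy but the oxygenation is not: C3 (as O-sulfate), C4, C5, C6, C7 and C4' all carry oxygen, and ring A keeps a single C–H (C8). Of five hydroxyls exactly one, the enolic 3-OH, must bear the sulfate, and it is neither the most acidic nor the most nucleophilic of them (7-OH and 4'-OH react first with SO3 complexes). The 3-sulfate is an enol sulfate next to C4=O: it survives base and hydrogenolysis, but dilute acid hydrolyses it and the Lewis acids that cleave methyl ethers destroy it, so every protecting group must leave by hydrogenolysis or before the sulfate arrives. The 5,6,7-trihydroxy ring A is a pyrogallol that autoxidises in base and is attacked by electrophilic oxidants, so it must stay masked until the last step. The C3–O bond is usually made by oxidising a 2'-hydroxychalcone, a reaction that is least reliable when C5 carries oxygen. The structure offers a way round both problems: the 4'-OH of ring B is para to C1', and C1' is conjugated through C2=C3 to C4=O, so the 4'-phenolate is a quinone methide enolate with carbanion character at C3. C3 is therefore the vinylogous para carbon of a phenolate, the kind of position at which alkaline peroxydisulfate installs an O-sulfate. The same para relation holds once more in ring A, where C6 is para to the phenol oxygen that becomes O1.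

## Retrosynthesis

**11 ⇒ 10.** Cut: the three benzyl C–O bonds at O5, O6 and O7. Hydrogenolysis is the one deprotection that leaves an enol sulfate alone. Cutting the O–S bond last instead (sulfating the free pentahydroxyflavone) would put sulfate on O7 and O4'. Precursor 10 is no simpler in skeleton, only masked. The forward step must not reduce C2=C3 and must keep acid away from the sulfate.

**10 ⇒ 8 (key).** Cut: the C3–O bond, removing the whole OSO3 unit and leaving C3–H. The neighbouring cut, O–S, needs a flavonol whose 3-OH is the only free hydroxyl, and so an extra oxidation step to make it. The C3–O cut merges oxidation and sulfation, because peroxydisulfate delivers oxygen that is already sulfated. Precursor 8 is a plain flavone with one free phenol, no C3 oxygen and no sulfur. The forward reaction requires the 4'-phenolate of 8 to attack the peroxide through C3 rather than C3'/C5', with ring A inert. That is why the three ring-A oxygens are benzylated and O4' is the one free hydroxyl.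

**8 ⇒ 6 (through 7).** Cut: O1–C2 and the C–H bonds at C2/C3 (oxidative cyclisation of a 2'-hydroxychalcone), plus the methoxymethyl acetal on O4'. Flavone-forming cyclisation is preferred to flavonol-forming cyclisation because it is indifferent to the C5 substituent. The MOM group exists only so that O4' can be told apart from the benzylated ring-A oxygens and freed before step 5; it leaves in the same operation that gives 8.

**6 ⇒ 4 + 5.** Cut: Cα=Cβ (Claisen–Schmidt). This divides the C15 skeleton into the C6–C2 ketone 4 and the C6–C1 aldehyde 5. The alternative C4–C4a cut would need a ring-A phenol with all three oxygens in place, which is not a catalogue compound.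

**4 ⇒ 3 ⇒ 1.** Cut: one benzyl C–O bond (selective benzylation of the unchelated hydroxyl of 3), then the ring C–O bond para to the phenolic OH of commercial 1 (Elbs oxidation through aryl sulfate 2). This installs the future C6 oxygen para to the future O1, the second use of the phenolate/para relation. 1 is a catalogue compound.

## Roads not taken

Alternative 1: (the obvious route) Cut the O–S bond, then C3–O and O1–C2 together. Forward: the all-benzyl 2'-hydroxychalcone A1 is oxidised with alkaline H2O2 (Algar–Flynn–Oyamada) to flavonol A2, whose 3-OH is the only free hydroxyl; SO3·NEt3 and hydrogenolysis follow. Why not: A1 has a benzyloxy group ortho to the carbonyl (the future C5–O). That group twists the aroyl unit out of the enone plane, the phenolate then closes 5-exo on Cα, and the aurone A3 competes with or overtakes A2. The target has exactly the substitution pattern for which this reaction is unreliable. The route also treats C3 twice (oxidise, then sulfate) for the same six steps, whereas the chosen plan does both at once and forms ring C by a cyclisation that ignores C5.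

Alternative 2: Cut C4–C4a, C3–C4 and O1–C2 at once. Forward: a three-component Pd-catalysed carbonylative Sonogashira annulation of iodophenol A4, CO and alkyne A5 gives flavone A6, followed by C3 hydroxylation to A2, sulfation and hydrogenolysis. Why not: the C–I bond of A4 sits between OH and OBn, so oxidative addition and CO insertion are hindered. The intermediate ynone can close 5-exo to A3 as well as 6-endo. A4 itself costs two steps. The three-component step leaves C3 bare, so oxidation and sulfation follow separately: seven steps, with the C3 problem untouched by the key step.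

Alternative 3: Cut all O–S bonds but one after the fact. Forward: make the unprotected aglycone A7 through methyl ethers and a global BBr3 demethylation, sulfate every reactive hydroxyl (SO3·NMe3) to the polysulfate A8, and let an arylsulfatase hydrolyse the aryl sulfates while the enol sulfate at O3 stays. Why not: the key step starts from a precursor more complex than its product. A8 is only one of several polysulfates that would form, because O6 is flanked on both sides and O5 is chelated. Whether the enzyme accepts a 6-sulfate between two substituents cannot be argued from structure. The free pyrogallol ring A is also carried through two basic steps in which it autoxidises, whereas the chosen plan keeps ring A benzylated until the sulfate is in place.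

Key step: step 5

## Route

Step 1
Reactants: 1 1-[2,4-bis(benzyloxy)-6-hydroxyphenyl]ethan-1-one (commercial)
Product: 3 1-[2,4-bis(benzyloxy)-3,6-dihydroxyphenyl]ethan-1-one, via aryl sulfate 2 (not isolated)
Conditions: K2S2O8 (1.1 equiv), KOH (aq.), pyridine, 0 °C → rt, dark; HCl to pH 4, Et2O wash; then 2 M HCl, 80 °C, N2
Reagents that add atoms: potassium peroxydisulfate, [K+].[K+].[O-]S(=O)(=O)OOS(=O)(=O)[O-]
Why: Elbs persulfate oxidation: the phenolate of 1 attacks the peroxide O–O bond through its para carbon (between the two benzyloxy groups) to give sulfate 2, whose acid hydrolysis (S–O cleavage) leaves the new phenol; the reaction type is established for 2-hydroxy-4,6-dialkoxyacetophenones, and benzyl ethers tolerate both the alkali and the dilute acid.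

Step 2
Reactants: 3 1-[2,4-bis(benzyloxy)-3,6-dihydroxyphenyl]ethan-1-one
Product: 4 1-[2,3,4-tris(benzyloxy)-6-hydroxyphenyl]ethan-1-one
Conditions: BnBr (1.05 equiv), K2CO3, acetone, 50 °C, N2
Reagents that add atoms: benzyl bromide, BrCc1ccccc1
Why: Williamson etherification; the 6-OH is held in a hydrogen bond to the acetyl C=O and is not alkylated under carbonate, so only the new 3-OH reacts, the standard way to differentiate the hydroxyls of 2,5-dihydroxyacetophenones.

Step 3
Reactants: 4 1-[2,3,4-tris(benzyloxy)-6-hydroxyphenyl]ethan-1-one; 5 4-(methoxymethoxy)benzaldehyde (commercial)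
Product: 6 (2E)-1-[2,3,4-tris(benzyloxy)-6-hydroxyphenyl]-3-[4-(methoxymethoxy)phenyl]prop-2-en-1-one
Conditions: KOH (50% aq.), EtOH–THF, rt, 48 h; then HCl (aq.) to pH 4
Reagents that add atoms: none
Why: Claisen–Schmidt condensation; E1cB dehydration under thermodynamic control should give only the E-enone, and the base-stable MOM acetal keeps the aldehyde electrophilic (a free 4-phenolate would deactivate it).

Step 4
Reactants: 6 (2E)-1-[2,3,4-tris(benzyloxy)-6-hydroxyphenyl]-3-[4-(methoxymethoxy)phenyl]prop-2-en-1-one
Product: 8 5,6,7-tris(benzyloxy)-2-(4-hydroxyphenyl)-4H-chromen-4-one, via MOM-protected flavone 7 (not isolated)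
Conditions: I2 (10 mol%), DMSO, 120 °C; then 3 M HCl (aq.), THF, 50 °C
Reagents that add atoms: none
Why: Iodine/DMSO oxidative cyclisation of a 2'-hydroxychalcone: 6-endo oxa-Michael addition gives the flavanone, α-iodination and loss of HI give flavone 7, and DMSO reoxidises HI; acetal hydrolysis then frees the 4'-OH while the benzyl ethers, which need hydrogenolysis or a strong Lewis acid, remain.

Step 5
Reactants: 8 5,6,7-tris(benzyloxy)-2-(4-hydroxyphenyl)-4H-chromen-4-one
Product: 10 5,6,7-tris(benzyloxy)-2-(4-hydroxyphenyl)-4-oxo-4H-chromen-3-yl hydrogen sulfate, via quinone methide sulfate 9 (not isolated)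
Conditions: K2S2O8 (1.2 equiv), KOH (4 equiv), pyridine–H2O 1:1, 5 °C → rt, dark, N2; AcOH to pH 7; K salt isolated by n-BuOH extraction or C18
Reagents that add atoms: potassium peroxydisulfate, [K+].[K+].[O-]S(=O)(=O)OOS(=O)(=O)[O-]
Why: Proposed new method: a vinylogous Elbs peroxydisulfate oxidation, argued as follows. KOH ionises the only free hydroxyl of 8 (O4'); the phenolate is delocalised through C1' and C2=C3 onto C3 and O4 (quinone methide enolate), and in the Hückel non-bonding orbital of this extended anion C3 has the same weight as C3'/C5'. As in the Elbs reaction the anion displaces sulfate from the O–O bond of S2O8(2−) through carbon, here C3, to give the 2-alkoxy-para-quinone methide 9 with the O-sulfate already on C3; loss of the doubly activated C3–H then rearomatises ring B and restores the pyranone, so 10 leaves as a phenolate whose C3 is blocked. Closest known reaction types: Elbs para-sulfooxylation of phenolates, the same oxidation of pyridones at the ring carbon flanking C=O, and C-protonation of 4-hydroxycinnamate phenolates at the vinylogous para carbon on the way to quinone methides; none has been shown at C3–H of a flavone. No ring is closed and no stereocentre is created in 10 (C3 of 9 is transient and racemic). The selectivity needed is C3 against C3'/C5' and against ring A: ring A has no free phenol (O5, whose para carbon C8 would otherwise be attacked, is benzylated), the true para carbon C1' is quaternary and can only pass its charge on to C3, and ortho attack is the slow channel of Elbs oxidations because the incoming dianion avoids the phenolate oxygen. The same phenolate makes C2 electron-rich, so hydroxide should not open the pyranone. Limiting the oxidant and working cold and dark keeps sulfate radicals away from the benzylic C–H bonds.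

Step 6
Reactants: 10 5,6,7-tris(benzyloxy)-2-(4-hydroxyphenyl)-4-oxo-4H-chromen-3-yl hydrogen sulfate
Product: 11 5,6,7-trihydroxy-2-(4-hydroxyphenyl)-4-oxo-4H-chromen-3-yl hydrogen sulfate (target)
Conditions: H2 (1 atm), 10% Pd/C, MeOH–THF, rt (on the K salt); filtration; Dowex 50W (H+), 0 °C, immediate lyophilisation
Reagents that add atoms: none
Why: Hydrogenolysis of the three aryl benzyl ethers, the usual last step for benzyl-protected flavonoid sulfates; sulfate monoester anions are neither cleaved nor catalyst poisons, the tetrasubstituted C2=C3 bond of the chromone should not be reduced at 1 atm, and no acid reaches the enol sulfate until the final cold proton exchange.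

## Compound list

1 | 1-[2,4-bis(benzyloxy)-6-hydroxyphenyl]ethan-1-one | CC(=O)c1c(O)cc(OCc2ccccc2)cc1OCc1ccccc1 | starting material
2 | 3-acetyl-2,6-bis(benzyloxy)-4-hydroxyphenyl hydrogen sulfate (potassium salt in the flask) | CC(=O)c1c(O)cc(OCc2ccccc2)c(OS(=O)(=O)O)c1OCc1ccccc1 | intermediate (not isolated)
3 | 1-[2,4-bis(benzyloxy)-3,6-dihydroxyphenyl]ethan-1-one | CC(=O)c1c(O)cc(OCc2ccccc2)c(O)c1OCc1ccccc1 | intermediate
4 | 1-[2,3,4-tris(benzyloxy)-6-hydroxyphenyl]ethan-1-one | CC(=O)c1c(O)cc(OCc2ccccc2)c(OCc2ccccc2)c1OCc1ccccc1 | intermediate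
5 | 4-(methoxymethoxy)benzaldehyde | COCOc1ccc(C=O)cc1 | starting material
6 | (2E)-1-[2,3,4-tris(benzyloxy)-6-hydroxyphenyl]-3-[4-(methoxymethoxy)phenyl]prop-2-en-1-one | COCOc1ccc(/C=C/C(=O)c2c(O)cc(OCc3ccccc3)c(OCc3ccccc3)c2OCc2ccccc2)cc1 | intermediate
7 | 5,6,7-tris(benzyloxy)-2-[4-(methoxymethoxy)phenyl]-4H-chromen-4-one | COCOc1ccc(-c2cc(=O)c3c(OCc4ccccc4)c(OCc4ccccc4)c(OCc4ccccc4)cc3o2)cc1 | intermediate (not isolated)
8 | 5,6,7-tris(benzyloxy)-2-(4-hydroxyphenyl)-4H-chromen-4-one | O=c1cc(-c2ccc(O)cc2)oc2cc(OCc3ccccc3)c(OCc3ccccc3)c(OCc3ccccc3)c12 | intermediate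
9 | 5,6,7-tris(benzyloxy)-4-oxo-2-(4-oxocyclohexa-2,5-dien-1-ylidene)-3,4-dihydro-2H-chromen-3-yl hydrogen sulfate (racemic at C3, transient) | O=C1C=CC(=C2Oc3cc(OCc4ccccc4)c(OCc4ccccc4)c(OCc4ccccc4)c3C(=O)C2OS(=O)(=O)O)C=C1 | intermediate (not isolated)
10 | 5,6,7-tris(benzyloxy)-2-(4-hydroxyphenyl)-4-oxo-4H-chromen-3-yl hydrogen sulfate | O=c1c(OS(=O)(=O)O)c(-c2ccc(O)cc2)oc2cc(OCc3ccccc3)c(OCc3ccccc3)c(OCc3ccccc3)c12 | intermediate
11 | 5,6,7-trihydroxy-2-(4-hydroxyphenyl)-4-oxo-4H-chromen-3-yl hydrogen sulfate | O=c1c(OS(=O)(=O)O)c(-c2ccc(O)cc2)oc2cc(O)c(O)c(O)c12 | target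

## Step count and least certain steps

Total step count: 6. Longest linear sequence: 6 steps (1 → 11); aldehyde 5 enters in step 3.

**Step 5 (key step, proposed new method).** Most likely to go wrong: the phenolate reacts through the ortho carbons of ring B (C3'/C5') or not at all. C3 shares its charge with O4, and reaching 9 costs the aromaticity of ring B, so the oxidant may sulfooxylate ring B or be consumed in oxidative coupling while 8 is returned. Fallback, known chemistry only, setting out from 8 and returning to the route at 10:
- 8 is acetylated (Ac2O, pyridine) to 4-[5,6,7-tris(benzyloxy)-4-oxo-4H-chromen-2-yl]phenyl acetate F1.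
- Dimethyldioxirane (acetone–CH2Cl2, 0 °C) epoxidises C2=C3 to the racemic epoxide 4-[4,5,6-tris(benzyloxy)-7-oxo-7,7a-dihydro-1aH-oxireno[2,3-b]chromen-1a-yl]phenyl acetate F2.
- A trace of p-TsOH opens the epoxide at C2 and tautomerises it to the flavonol 4-[5,6,7-tris(benzyloxy)-3-hydroxy-4-oxo-4H-chromen-2-yl]phenyl acetate F3, in which the 3-OH is the only free hydroxyl.
- SO3·NEt3 (DMF, 50 °C) gives the sulfate 4-[5,6,7-tris(benzyloxy)-4-oxo-3-(sulfooxy)-4H-chromen-2-yl]phenyl acetate F4.
- K2CO3 in MeOH at 0 °C removes the aryl acetate, which the sulfate tolerates, and gives 10.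

**Step 1.** Most likely to go wrong: the oxidation stalls at partial conversion. The lipophilic phenolate is poorly exposed to the aqueous oxidant, the para carbon lies between two benzyloxy groups, and the product competes for persulfate, so radical coupling and ortho attack gain ground. Fallback, setting out from 1 and returning at 3: Teuber oxidation with Fremy's salt (KH2PO4 buffer, acetone–water) converts the phenol into the para-quinone 2-acetyl-3,5-bis(benzyloxy)cyclohexa-2,5-diene-1,4-dione F5, and aqueous Na2S2O4 reduces it to hydroquinone 3.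

**Step 4.** Most likely to go wrong: the HI formed in the iodine cycle cleaves the chelation-activated benzyl ether at O5, and iodine substitutes ring B once the MOM group has gone. Fallback, setting out from 6 and returning at 7: NaOAc in refluxing EtOH isomerises 6 to the racemic flavanone 5,6,7-tris(benzyloxy)-2-[4-(methoxymethoxy)phenyl]-2,3-dihydro-4H-chromen-4-one F6. DDQ in refluxing dioxane dehydrogenates it by hydride abstraction at C2, with no HI or iodine present, to 7, which the acid stage of step 4 takes to 8.

**Step 3.** Most likely to go wrong: slow and incomplete condensation. The ketone is flanked by a benzyloxy group and a chelated phenolate, so its enolate forms reluctantly and the aldehyde is lost to Cannizzaro disproportionation. Fallback, setting out from 4 and returning at 8 (steps 3 and 4 are bypassed) by the Baker–Venkataraman route: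
- 4 is esterified with 4-(methoxymethoxy)benzoic acid F7 (EDC, DMAP, CH2Cl2) to 2-acetyl-3,4,5-tris(benzyloxy)phenyl 4-(methoxymethoxy)benzoate F8.
- KOH in pyridine (50 °C) shifts the aroyl group to carbon, giving the diketone 1-[2,3,4-tris(benzyloxy)-6-hydroxyphenyl]-3-[4-(methoxymethoxy)phenyl]propane-1,3-dione F9.
- Aqueous HCl in AcOH (60 °C) closes the pyranone with loss of water, cleaves the MOM acetal, and gives 8.

## Further compounds

F1 | step 5 | 4-[5,6,7-tris(benzyloxy)-4-oxo-4H-chromen-2-yl]phenyl acetate | CC(=O)Oc1ccc(-c2cc(=O)c3c(OCc4ccccc4)c(OCc4ccccc4)c(OCc4ccccc4)cc3o2)cc1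
F2 | step 5 | 4-[4,5,6-tris(benzyloxy)-7-oxo-7,7a-dihydro-1aH-oxireno[2,3-b]chromen-1a-yl]phenyl acetate (racemic) | CC(=O)Oc1ccc(C23OC2C(=O)c2c(OCc4ccccc4)c(OCc4ccccc4)c(OCc4ccccc4)cc2O3)cc1
F3 | step 5 | 4-[5,6,7-tris(benzyloxy)-3-hydroxy-4-oxo-4H-chromen-2-yl]phenyl acetate | CC(=O)Oc1ccc(-c2oc3cc(OCc4ccccc4)c(OCc4ccccc4)c(OCc4ccccc4)c3c(=O)c2O)cc1
F4 | step 5 | 4-[5,6,7-tris(benzyloxy)-4-oxo-3-(sulfooxy)-4H-chromen-2-yl]phenyl acetate | CC(=O)Oc1ccc(-c2oc3cc(OCc4ccccc4)c(OCc4ccccc4)c(OCc4ccccc4)c3c(=O)c2OS(=O)(=O)O)cc1
F5 | step 1 | 2-acetyl-3,5-bis(benzyloxy)cyclohexa-2,5-diene-1,4-dione | CC(=O)C1=C(OCc2ccccc2)C(=O)C(OCc2ccccc2)=CC1=O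
F6 | step 4 | 5,6,7-tris(benzyloxy)-2-[4-(methoxymethoxy)phenyl]-2,3-dihydro-4H-chromen-4-one (racemic) | COCOc1ccc(C2CC(=O)c3c(OCc4ccccc4)c(OCc4ccccc4)c(OCc4ccccc4)cc3O2)cc1
F7 | step 3 | 4-(methoxymethoxy)benzoic acid | COCOc1ccc(C(=O)O)cc1
F8 | step 3 | 2-acetyl-3,4,5-tris(benzyloxy)phenyl 4-(methoxymethoxy)benzoate | COCOc1ccc(C(=O)Oc2cc(OCc3ccccc3)c(OCc3ccccc3)c(OCc3ccccc3)c2C(C)=O)cc1
F9 | step 3 | 1-[2,3,4-tris(benzyloxy)-6-hydroxyphenyl]-3-[4-(methoxymethoxy)phenyl]propane-1,3-dione | COCOc1ccc(C(=O)CC(=O)c2c(O)cc(OCc3ccccc3)c(OCc3ccccc3)c2OCc2ccccc2)cc1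
A1 | alternative 1 | (2E)-1-[2,3,4-tris(benzyloxy)-6-hydroxyphenyl]-3-[4-(benzyloxy)phenyl]prop-2-en-1-one | O=C(/C=C/c1ccc(OCc2ccccc2)cc1)c1c(O)cc(OCc2ccccc2)c(OCc2ccccc2)c1OCc1ccccc1
A2 | alternative 1 | 5,6,7-tris(benzyloxy)-2-[4-(benzyloxy)phenyl]-3-hydroxy-4H-chromen-4-one | O=c1c(O)c(-c2ccc(OCc3ccccc3)cc2)oc2cc(OCc3ccccc3)c(OCc3ccccc3)c(OCc3ccccc3)c12
A3 | alternative 1 | (2Z)-4,5,6-tris(benzyloxy)-2-[4-(benzyloxy)benzylidene]-1-benzofuran-3(2H)-one | O=C1/C(=C/c2ccc(OCc3ccccc3)cc2)Oc2cc(OCc3ccccc3)c(OCc3ccccc3)c(OCc3ccccc3)c21
A4 | alternative 2 | 3,4,5-tris(benzyloxy)-2-iodophenol | Oc1cc(OCc2ccccc2)c(OCc2ccccc2)c(OCc2ccccc2)c1I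
A5 | alternative 2 | 1-(benzyloxy)-4-ethynylbenzene | C#Cc1ccc(OCc2ccccc2)cc1
A6 | alternative 2 | 5,6,7-tris(benzyloxy)-2-[4-(benzyloxy)phenyl]-4H-chromen-4-one | O=c1cc(-c2ccc(OCc3ccccc3)cc2)oc2cc(OCc3ccccc3)c(OCc3ccccc3)c(OCc3ccccc3)c12
A7 | alternative 3 | 3,5,6,7-tetrahydroxy-2-(4-hydroxyphenyl)-4H-chromen-4-one | O=c1c(O)c(-c2ccc(O)cc2)oc2cc(O)c(O)c(O)c12
A8 | alternative 3 | 5-hydroxy-4-oxo-2-[4-(sulfooxy)phenyl]-4H-chromene-3,6,7-triyl tris(hydrogen sulfate) | O=c1c(OS(=O)(=O)O)c(-c2ccc(OS(=O)(=O)O)cc2)oc2cc(OS(=O)(=O)O)c(OS(=O)(=O)O)c(O)c12
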